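Product in this flask comes off catalyst intermediate B while substrate arrives by the clock, so hold the one rate against the other.

substrate 0.020 M (fed, over 4.0 h); capture agent 0.400 mM; free catalyst 0.50 mM; time 5.0 h

    substrate + free catalyst → catalyst intermediate A (k1 = 250 L mol⁻¹ min⁻¹)
    catalyst intermediate A ⇌ catalyst intermediate B (K2 = 0.71, k2 = 0.38 min⁻¹)
    catalyst intermediate B → free catalyst + product (k3 = 0.34 min⁻¹)
    catalyst intermediate A + capture agent → trapped intermediate (k4 = 15 L mol⁻¹ min⁻¹)
    2 catalyst intermediate B → spent catalyst (k5 = 2.2 L mol⁻¹ min⁻¹)

- percentages count the substrate that a species holds: one spent catalyst counts as two
- two of one species on the left: rate k times its square, two consumed each time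
- the reaction counts as stopped when no species that holds the substrate changes by six tenths of a point or more over the second half of the time
- run time (flask): 5.0 h

- the state of affairs at 5.0 h: stopped, and by what, or still going (no working catalyst is left / forward and back rates have come level / all of the substrate has reacted / it is still moving)
- share of the substrate used up at 5.0 h
- product at 5.0 h, in percent of the substrate charged
- amount of product if the flask were left three thousand times as long, in percent of the substrate charged

Take the round with substrate plentiful. Steady state in catalyst intermediate B gives a turnover of 0.103 min⁻¹ per working catalyst, with 69.7% of the pair sitting as catalyst intermediate A, the resting state. In fractions of the substrate charge, that makes a ceiling of 0.154 h⁻¹ against a feed of 0.250 h⁻¹. Their quotient, feed over ceiling, is the overfeed ratio 1.62; one is the zero of the scale, where the round just keeps pace. Here the feed is faster than the ceiling, so substrate piles up.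

So draw your product curve. Substrate at 2.06% of the charge runs the round at half its ceiling, and the feed must also load the catalyst, 2.50% of the charge. So the product slope starts at zero and climbs toward the ceiling, which itself sinks as capture agent removes catalyst intermediate A. Working share and ceiling follow from second-order capture on that resting share:

| time | working share | ceiling on product slope |
|---|---|---|
| start | 100% | 0.154 h⁻¹ |
| 2.50 h | 63.3% | 0.0975 h⁻¹ |
| 5.00 h | 48.1% | 0.0741 h⁻¹ |

Simpson's weighting of these rows gives me 51.6% product under the ceiling, a figure that runs high by the slow start, still climbing at the end, and about 54.1% conversion, counting substrate bound on catalyst. Capture agent amounts to 80.0% of the catalyst, so catalyst survives and the curve runs up to 98.0%, spent catalyst apart.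

The forecast says it is still moving, with 47% conversion, 45% product and 98% in the long run: “substrate piles up while the capture agent slowly eats the catalyst”. Its product stands lower than mine.

The flask gives it is still moving, with 48.6% conversion, 46.1% product and 98.2% in the long run. At 4.00 h, the end of the feed, this flask holds 38.4% product and trapped intermediate at 43.5% of the catalyst, so the overfeed ratio read across the whole feed is 2.60, above the starting 1.62. The flask with 0.0020 M of free catalyst starts at a ratio of 0.405, below one, and at 5.00 h it holds 98.0% product at 100% conversion.

The numbers of this flask come from no measurement; the run is a simulation.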